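The amounts first: 0.24 M of D went in with 4.80 mM of E, and the charge of Q was mine to find.

D 0.24 M; E 4.80 mM; time 10 d

- the concentration of Q at which the part of the D that has reacted at 10 d is just 90%, in M

    2 D → D2 (k1 = 0.050 M⁻¹ h⁻¹)
    Q + X ⇌ Q.X, settled at all times (K2 = 8700 M⁻¹)
    D + Q ⇌ X + G (K3 = 2.9, k3 = 0.33 M⁻¹ h⁻¹)
    D + E → D.E (k4 = 6.6 M⁻¹ h⁻¹)

1. I started with the binding of X to Q, held at balance. With free Q near 0.24 M, bound X over free X is 2090, so I priced each exchange D + Q ⇌ X + G at two Q: one consumed, one taken up by the released X.

2. Next came the time constants at that level. E catches D in 0.631 h, the exchange runs in 12.6 h, dimerisation in 41.7 h, and the run lasts 240 h. E therefore acts first, on 2.00% of the D.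

3. The target leaves 0.0240 M of D. Dimerisation raises 1/[D] by 24.0 M⁻¹ over the run, so it can bring D down to that from a start of 0.0566 M.

4. Adding the exchange and the binding gives D + two Q ⇌ Q.X + G, with K = 25200 M⁻¹. If T exchanges are done and balance stands, Q.X and G both equal T, and the charge of Q is about 2T plus free Q. The free share is then s = 1/(1 + 2√(K[D])). At the target this is 1.99%, the leftover share.

5. The leftover is the small correction: Q charged = 2T/(1 − s). Taking T as the D charged minus E's charge and the 0.0566 M, I got 0.364 M. I took this as an estimate on the high side, because the exchange is faster than dimerisation by a factor of 3.31, so the two run side by side, whereas I had started dimerisation at 0.0566 M.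

6. The forecast said 0.3 M, noting that “the tight Q.X binding makes each turn of step 3 use up two Q”.

7. The simulation gave 0.286 M, which is 0.0780 M below my estimate.

In that flask, 1.91% of the charged Q was still free at 10.0 d, against the leftover share of 1.99%. At 5.00 d, 85.9% of the D had been used, so s comes to 1.68%, and the flask read more than that: 1.98% at 5.00 d.

(Its constants are made up; what happens was integrated by code.)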